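The target is the [4+2] dimer of one xanthanolide monomer (trans-lactone 16), oxidised at C1. Everything rests on making the monomer's cycloheptene (C1, C5–C10) from a cyclohexanone of the carvone series. The key step exploits that C5 is an unsubstituted CH flanked by the side-chain carbon C1 and by C6. Trimethylsilyldiazomethane inserts C5 between the carbonyl carbon C1 and C6, and the ensuing silyl shift gives the C1=C5 enol silane, so ring size and position of the future diene are set in one operation. The precursor is the all-equatorial cyclohexanone 7, which already holds C7, C8 and C10. Triflation, Heck coupling, lactonisation, thermal dimerisation and dienolate oxygenation finish the route.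

Key step: step 6

Remark on labels: xanthane numbering is used for each C15 half: ring C1, C5, C6, C7, C8, C9, C10; side chain C2=C3–C4(=O)–C15 on C1; methyl C14 on C10; lactone carbons C11 (on C7), C12 (carbonyl, bound to O on C8) and C13 (methylene). Primed labels belong to the half whose methylene lactone becomes the spiro lactone. In the ring numbering of 1–7, C1 (carbonyl) becomes C1, C2 becomes C10, C4 becomes C8, C5 becomes C7.

Remark on the chemistry: both halves of the target have the same configuration (7S,8R,10S), so a single monomer, the C10 epimer of ent-xanthatin, is dimerised.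

Step 1
Reactants: 1 (S)-(+)-carvone
Product: 2 (5R)-1-(tert-butyldimethylsilyloxy)-2-methyl-5-(prop-1-en-2-yl)cyclohexa-1,3-diene (linear dienol ether; C5 is spatially as in 1, only the CIP letter changes)
Conditions: KOt-Bu, THF–DMPU, −40 → 0 °C; then TBSCl, −78 → 0 °C
Reagents that add atoms: tert-butyldimethylsilyl chloride, CC(C)(C)[Si](C)(C)Cl
Why: Reversible (thermodynamic) enolisation of the enone removes a γ-hydrogen at C4 and should give the linear, fully conjugated potassium dienolate, which the hard silyl chloride traps on oxygen (thermodynamic dienolate formation and O-silylation); C5 is not touched.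

Step 2
Reactants: 2 linear dienol silyl ether
Product: 3 (4R,5S)-4-hydroxy-2-methyl-5-(prop-1-en-2-yl)cyclohex-2-en-1-one (4-OH trans to the isopropenyl group)
Conditions: mCPBA, NaHCO3, CH2Cl2–H2O, −10 °C
Reagents that add atoms: 3-chloroperbenzoic acid, OOC(=O)c1cccc(Cl)c1
Why: Vinylogous Rubottom oxidation, in which the peracid should attack the electron-rich diene at its unhindered terminus C4 from the face opposite the neighbouring isopropenyl group, and collapse of the epoxide with loss of the silyl group gives the γ-hydroxy enone with the new C–O bond trans to the C5 substituent.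

Step 3
Reactants: 3 trans-4-hydroxycarvone
Product: 4 (4R,5S)-4-hydroxy-5-(3-hydroxyprop-1-en-2-yl)-2-methylcyclohex-2-en-1-one
Conditions: SeO2 (cat.), t-BuOOH, CH2Cl2, rt
Reagents that add atoms: selenium dioxide, O=[Se]=O (oxygen donor, turned over by tert-butyl hydroperoxide, CC(C)(C)OO)
Why: Riley-type allylic hydroxylation (ene reaction, then [2,3]-shift) should take place at the methyl group of the electron-rich 1,1-disubstituted alkene, whereas the electron-poor enone alkene and its carbinol are left alone.

Step 4
Reactants: 4 diol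
Product: 5 (4R,5S)-4-(tert-butyldimethylsilyloxy)-5-[3-(tert-butyldimethylsilyloxy)prop-1-en-2-yl]-2-methylcyclohex-2-en-1-one
Conditions: TBSCl, imidazole, DMF, rt → 40 °C
Reagents that add atoms: tert-butyldimethylsilyl chloride, CC(C)(C)[Si](C)(C)Cl
Why: Standard silyl ether formation on both hydroxyl groups gives ethers that survive hydride, Lewis acid, methyllithium and palladium in the following steps.

Step 5
Reactants: 5 bis-silyl enone
Product: 7 (2S,4R,5S)-4-(tert-butyldimethylsilyloxy)-5-[3-(tert-butyldimethylsilyloxy)prop-1-en-2-yl]-2-methylcyclohexan-1-one (all substituents equatorial), via lithium enolate 6 (not isolated)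
Conditions: LiBH(s-Bu)3, THF, −78 °C; then MeOH, −78 °C → rt
Reagents that add atoms: none
Why: Conjugate (1,4) hydride reduction of the β-unsubstituted enone by the bulky borohydride gives the enolate, and protonation followed by methoxide equilibration of the only epimerisable centre C2 should place the methyl group equatorial, cis to the C4 silyloxy group and trans to the C5 side chain (thermodynamic control in the chair).

Step 6
Reactants: 7 all-equatorial cyclohexanone
Product: 9 (4S,5R,7S)-5-(tert-butyldimethylsilyloxy)-4-[3-(tert-butyldimethylsilyloxy)prop-1-en-2-yl]-7-methyl-1-(trimethylsilyloxy)cyclohept-1-ene, via alpha-silyl cycloheptanone 8 (not isolated)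
Conditions: Me3SiCHN2, Sc(OTf)3 (cat.), toluene, −78 → 23 °C; then 60 °C
Reagents that add atoms: trimethylsilyldiazomethane, C[Si](C)(C)C=[N+]=[N-]
Why: Sc(OTf)3 activates the ketone, the nucleophilic carbon of the diazoalkane adds to C1, and the β-oxido diazonium loses N2 with a 1,2-shift of the unsubstituted C6 methylene, so the new CH(SiMe3) carbon (C5) is inserted between C1 and C6; a 1,3-Brook (carbon-to-oxygen) silyl shift then turns the α-silyl cycloheptanone into the C1=C5 enol silane, which is inert to a second homologation. The closest known reaction type is the Lewis-acid-catalysed diazoalkane–ketone homologation (Tiffeneau–Demjanov-type ring expansion) with trimethylsilyldiazomethane. No new ring is closed; the existing six-membered ring is enlarged to the seven-membered one by the 1,2-alkyl shift. No lasting stereocentre is formed (C5 ends sp2), C7 and C8 are carried over unchanged, and C10 is the thermodynamically preferred pseudo-equatorial epimer should it enolise. The step needs migration of C6 rather than of the methyl-bearing C10; the methyl branch at C10 and the bulky silyl group on the diazo carbon should secure migration of the less substituted carbon. The silyl shift then translates this regiochemistry into the position of the enol double bond, which fixes where the diene will be.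

Step 7
Reactants: 9 cycloheptenyl trimethylsilyl ether
Product: 11 (4S,5R,7S)-5-(tert-butyldimethylsilyloxy)-4-[3-(tert-butyldimethylsilyloxy)prop-1-en-2-yl]-7-methylcyclohept-1-en-1-yl trifluoromethanesulfonate, via lithium enolate 10 (not isolated)
Conditions: MeLi, THF, 0 °C; then PhNTf2, −78 °C → rt
Reagents that add atoms: N-phenylbis(trifluoromethanesulfonimide), O=S(=O)(N(c1ccccc1)S(=O)(=O)C(F)(F)F)C(F)(F)F
Why: Methyllithium cleaves the Si–O bond and releases the lithium enolate without loss of regiochemistry, and triflyl transfer from PhNTf2 gives the C1=C5 enol triflate (regiospecific enolate generation from an enol silane, then O-triflation).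

Step 8
Reactants: 11 enol triflate; 12 methyl vinyl ketone
Product: 13 (3E)-4-[(4S,5R,7S)-5-(tert-butyldimethylsilyloxy)-4-[3-(tert-butyldimethylsilyloxy)prop-1-en-2-yl]-7-methylcyclohept-1-en-1-yl]but-3-en-2-one
Conditions: Pd(OAc)2 (cat.), PPh3, Et3N, DMF, 60 °C
Reagents that add atoms: none
Why: Mizoroki–Heck reaction of the alkenyl triflate with the enone should give the (E)-dienone by syn insertion and syn β-hydride elimination, and the hindered 1,1-disubstituted alkene of the side chain does not compete with the excess of unhindered enone.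

Step 9
Reactants: 13 bis-silyl dienone
Product: 14 (3E)-4-[(4S,5R,7S)-5-hydroxy-4-(3-hydroxyprop-1-en-2-yl)-7-methylcyclohept-1-en-1-yl]but-3-en-2-one
Conditions: HF·pyridine, THF–pyridine, 0 °C → rt
Reagents that add atoms: none
Why: Fluoride-mediated cleavage of both silyl ethers (desilylation) frees the 1,4-diol without touching the dienone.

Step 10
Reactants: 14 diol
Product: 16 (3aS,7S,8aR)-7-methyl-3-methylidene-6-[(1E)-3-oxobut-1-en-1-yl]-3,3a,4,7,8,8a-hexahydro-2H-cyclohepta[b]furan-2-one (monomer, C10 epimer of ent-xanthatin), via lactol 15 (not isolated)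
Conditions: TEMPO (cat.), PhI(OAc)2, CH2Cl2, rt
Reagents that add atoms: none
Why: Oxoammonium (TEMPO) oxidation is selective for the primary allylic alcohol; the aldehyde closes onto the C8 hydroxyl to the lactol, which is oxidised further to the trans-fused α-methylene lactone (oxidative lactonisation of a 1,4-diol), with C7 and C8 unchanged.

Step 11
Reactants: 16 monomer (two molecules)
Product: 17 Diels–Alder dimer: cyclohexene ring C1=C2–C3(H)(acetyl)–C11'–C13'H2–C5(H), fused to the first cycloheptane at C1/C5 and spiro at C11' to the lactone of the second half; H5 cis to C12'=O and to H3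
Conditions: neat (or concentrated in toluene), BHT (cat.), 100 °C, sealed tube, dark
Reagents that add atoms: none
Why: Thermal Diels–Alder homodimerisation, in which the C5=C1–C2=C3 diene of one molecule should add to the exocyclic C11'=C13' alkene of a second with ortho regiochemistry (C5–C13' and C3–C11'), with the lactone carbonyl exo as is usual for s-cis-locked α-methylene lactones (sets the spiro centre C11' and H3 cis to H5), on the dienophile face opposite its C6' methylene, and by chair-like axial attack on C5 of the all-equatorial cycloheptene anti to the pseudo-axial C6–H, that is on the face of the C10 methyl and the C8 oxygen (sets C5).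

Step 12
Reactants: 17 Diels–Alder dimer
Product: 19 target CNP0168949.4 (C1 hydroxyl cis to H5, alkene C2=C3 conjugated with the acetyl group), via C1 hydroperoxide 18 (not isolated)
Conditions: O2 (1 atm), DBU (cat.), MeCN, 0 °C; then PPh3, 0 °C
Reagents that add atoms: dioxygen, O=O
Why: The doubly activated C3–H of the β,γ-unsaturated ketone is removed by the amidine and the linear dienolate is oxygenated by O2 at its γ-terminus C1, which moves the alkene into conjugation (dienolate autoxidation); attack should come from the face of H5 and H10, anti to the C10 methyl, to give the cis ring fusion, and PPh3 reduces the hydroperoxide to the tertiary alcohol.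

Compound list
1 | (S)-(+)-carvone, (5S)-2-methyl-5-(prop-1-en-2-yl)cyclohex-2-en-1-one | CC1=CC[C@@H](CC1=O)C(C)=C | starting material
2 | (5R)-1-(tert-butyldimethylsilyloxy)-2-methyl-5-(prop-1-en-2-yl)cyclohexa-1,3-diene | CC1=C(O[Si](C)(C)C(C)(C)C)C[C@@H](C(C)=C)C=C1 | intermediate
3 | (4R,5S)-4-hydroxy-2-methyl-5-(prop-1-en-2-yl)cyclohex-2-en-1-one | O[C@@H]1C=C(C)C(=O)C[C@H]1C(C)=C | intermediate
4 | (4R,5S)-4-hydroxy-5-(3-hydroxyprop-1-en-2-yl)-2-methylcyclohex-2-en-1-one | O[C@@H]1C=C(C)C(=O)C[C@H]1C(=C)CO | intermediate
5 | (4R,5S)-4-(tert-butyldimethylsilyloxy)-5-[3-(tert-butyldimethylsilyloxy)prop-1-en-2-yl]-2-methylcyclohex-2-en-1-one | CC(C)(C)[Si](C)(C)O[C@@H]1C=C(C)C(=O)C[C@H]1C(=C)CO[Si](C)(C)C(C)(C)C | intermediate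
6 | lithium (4R,5S)-4-(tert-butyldimethylsilyloxy)-5-[3-(tert-butyldimethylsilyloxy)prop-1-en-2-yl]-2-methylcyclohex-1-en-1-olate | CC(C)(C)[Si](C)(C)O[C@@H]1CC(C)=C(O[Li])C[C@H]1C(=C)CO[Si](C)(C)C(C)(C)C | intermediate (not isolated)
7 | (2S,4R,5S)-4-(tert-butyldimethylsilyloxy)-5-[3-(tert-butyldimethylsilyloxy)prop-1-en-2-yl]-2-methylcyclohexan-1-one | CC(C)(C)[Si](C)(C)O[C@@H]1C[C@H](C)C(=O)C[C@H]1C(=C)CO[Si](C)(C)C(C)(C)C | intermediate
8 | (2S,4R,5S)-4-(tert-butyldimethylsilyloxy)-5-[3-(tert-butyldimethylsilyloxy)prop-1-en-2-yl]-2-methyl-7-(trimethylsilyl)cycloheptan-1-one (C7 epimers) | CC(C)(C)[Si](C)(C)O[C@@H]1C[C@H](C)C(=O)C([Si](C)(C)C)C[C@H]1C(=C)CO[Si](C)(C)C(C)(C)C | intermediate (not isolated)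
9 | (4S,5R,7S)-5-(tert-butyldimethylsilyloxy)-4-[3-(tert-butyldimethylsilyloxy)prop-1-en-2-yl]-7-methyl-1-(trimethylsilyloxy)cyclohept-1-ene | CC(C)(C)[Si](C)(C)O[C@@H]1C[C@H](C)C(O[Si](C)(C)C)=CC[C@H]1C(=C)CO[Si](C)(C)C(C)(C)C | intermediate
10 | lithium (4S,5R,7S)-5-(tert-butyldimethylsilyloxy)-4-[3-(tert-butyldimethylsilyloxy)prop-1-en-2-yl]-7-methylcyclohept-1-en-1-olate | CC(C)(C)[Si](C)(C)O[C@@H]1C[C@H](C)C(O[Li])=CC[C@H]1C(=C)CO[Si](C)(C)C(C)(C)C | intermediate (not isolated)
11 | (4S,5R,7S)-5-(tert-butyldimethylsilyloxy)-4-[3-(tert-butyldimethylsilyloxy)prop-1-en-2-yl]-7-methylcyclohept-1-en-1-yl trifluoromethanesulfonate | CC(C)(C)[Si](C)(C)O[C@@H]1C[C@H](C)C(OS(=O)(=O)C(F)(F)F)=CC[C@H]1C(=C)CO[Si](C)(C)C(C)(C)C | intermediate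
12 | methyl vinyl ketone (but-3-en-2-one) | CC(=O)C=C | starting material
13 | (3E)-4-[(4S,5R,7S)-5-(tert-butyldimethylsilyloxy)-4-[3-(tert-butyldimethylsilyloxy)prop-1-en-2-yl]-7-methylcyclohept-1-en-1-yl]but-3-en-2-one | CC(C)(C)[Si](C)(C)O[C@@H]1C[C@H](C)C(/C=C/C(C)=O)=CC[C@H]1C(=C)CO[Si](C)(C)C(C)(C)C | intermediate
14 | (3E)-4-[(4S,5R,7S)-5-hydroxy-4-(3-hydroxyprop-1-en-2-yl)-7-methylcyclohept-1-en-1-yl]but-3-en-2-one | O[C@@H]1C[C@H](C)C(/C=C/C(C)=O)=CC[C@H]1C(=C)CO | intermediate
15 | (3aS,7S,8aR)-2-hydroxy-7-methyl-3-methylidene-6-[(1E)-3-oxobut-1-en-1-yl]-3,3a,4,7,8,8a-hexahydro-2H-cyclohepta[b]furan (lactol, C2 epimers) | C=C1C(O)O[C@@H]2C[C@H](C)C(/C=C/C(C)=O)=CC[C@@H]12 | intermediate (not isolated)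
16 | (3aS,7S,8aR)-7-methyl-3-methylidene-6-[(1E)-3-oxobut-1-en-1-yl]-3,3a,4,7,8,8a-hexahydro-2H-cyclohepta[b]furan-2-one (monomer) | C=C1C(=O)O[C@@H]2C[C@H](C)C(/C=C/C(C)=O)=CC[C@@H]12 | intermediate
17 | Diels–Alder dimer of 16 (1-deoxy-1,2-didehydro-2,3-dihydro precursor of the target) | C=C1C(=O)O[C@@H]2C[C@H](C)C3=C[C@H](C(C)=O)[C@]4(C[C@@H]3C[C@@H]12)C(=O)O[C@@H]1C[C@H](C)C(/C=C/C(C)=O)=CC[C@H]14 | intermediate
18 | C1 hydroperoxide of the target | C=C1C(=O)O[C@@H]2C[C@H](C)[C@]3(OO)C=C(C(C)=O)[C@]4(C[C@@H]3C[C@@H]12)C(=O)O[C@@H]1C[C@H](C)C(/C=C/C(C)=O)=CC[C@H]14 | intermediate (not isolated)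
19 | CNP0168949.4 | C=C1C(=O)O[C@@H]2C[C@H](C)[C@]3(O)C=C(C(C)=O)[C@]4(C[C@@H]3C[C@@H]12)C(=O)O[C@@H]1C[C@H](C)C(/C=C/C(C)=O)=CC[C@H]14 | target

Total step count: 12
Longest linear sequence: 12 steps (1 → 19)

Steps most likely to fail

Step 11. The cycloaddition of two electron-poor partners may be too slow to outrun polymerisation, and at the temperature needed the facial discrimination at C5 of the flexible cycloheptene may erode. The fallback sets out from 16. Luche reduction (NaBH4, CeCl3·7H2O, MeOH, −78 °C) of the side-chain ketone should give the dienol (3aS,7S,8aR)-6-[(1E)-3-hydroxybut-1-en-1-yl]-7-methyl-3-methylidene-3,3a,4,7,8,8a-hexahydro-2H-cyclohepta[b]furan-2-one F1 as both carbinol epimers. This electron-richer, normal-demand diene should dimerise with its own methylene lactone at lower temperature (toluene, 50 °C) to the bis-carbinol dimer F2. Dess–Martin oxidation of both carbinols comes back to the route at 17.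

Step 1. Equilibration to the linear dienolate may be incomplete, so that kinetic deprotonation at C6 delivers the cross-conjugated dienol ether and the oxygen then enters at the wrong carbon. The fallback sets out from 1 and avoids enolates. Acid-catalysed enol acetylation under thermodynamic control (isopropenyl acetate, TsOH cat., reflux) should give the linear dienol acetate (5R)-2-methyl-5-(prop-1-en-2-yl)cyclohexa-1,3-dien-1-yl acetate F3. Buffered peracid oxidation (mCPBA, NaHCO3, CH2Cl2–H2O) at C4 with loss of the acetyl group comes back to the route at 3.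

Step 12. The amidine may add to the methylene lactone, or the oxygenation may show poor regio- and facial control. The fallback sets out from 17 and uses a Schenck ene reaction with singlet oxygen (O2, tetraphenylporphyrin, visible light, CH2Cl2, −20 °C), which needs no base. The oxygen should bind C1 while H3 is abstracted on the same face, the face of H5, giving hydroperoxide 18 directly; PPh3 then comes back to the route at 19. No new compound is made.

Further compounds
F1 | step 11 | (3aS,7S,8aR)-6-[(1E)-3-hydroxybut-1-en-1-yl]-7-methyl-3-methylidene-3,3a,4,7,8,8a-hexahydro-2H-cyclohepta[b]furan-2-one (carbinol epimers) | C=C1C(=O)O[C@@H]2C[C@H](C)C(/C=C/C(C)O)=CC[C@@H]12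
F2 | step 11 | bis-carbinol Diels–Alder dimer (17 with both side-chain ketones reduced) | C=C1C(=O)O[C@@H]2C[C@H](C)C3=C[C@H](C(C)O)[C@]4(C[C@@H]3C[C@@H]12)C(=O)O[C@@H]1C[C@H](C)C(/C=C/C(C)O)=CC[C@H]14
F3 | step 1 | (5R)-2-methyl-5-(prop-1-en-2-yl)cyclohexa-1,3-dien-1-yl acetate | CC1=C(OC(C)=O)C[C@@H](C(C)=C)C=C1
F0 | step 12 | none | none
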